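Assumption: the target has no stereocentre and no stereogenic double bond, so "the single enantiomer given" is the one achiral compound C28H26O5; no stereocontrol is needed.

**Retrosynthetic overview**
1. Target ⇐ one global Lewis-acid deprotection (two aryl methyl ethers and one catechol isopropylidene ketal) of the fully protected bis(bibenzyl).
2. Protected bis(bibenzyl) ⇐ Ullmann diaryl ether coupling (ring B oxygen to ring C carbon) of an A–B phenol with a C–D aryl bromide.
3. C–D aryl bromide ⇐ new Sc-catalysed ortho-C–H anti-Markovnikov addition of catechol acetonide (ring D) to 3-bromo-4-methoxystyrene (ring C), the styrene coming from the aldehyde by Wittig methylenation.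
4. A–B phenol ⇐ one-pot hydroboration / B-alkyl Suzuki coupling of 3-vinylanisole (ring A) with 4-iodophenol (ring B).
5. No ring is formed; all four benzene rings are bought. Bond order: C–D bridge, A–B bridge, then the B–O–C ether.

**Route**

Step 1
Reactants: 1 3-bromo-4-methoxybenzaldehyde
Product: 2 2-bromo-4-ethenyl-1-methoxybenzene (3-bromo-4-methoxystyrene)
Conditions: Ph3PCH3Br, KOtBu, THF, 0 °C → rt
Reagents that add atoms: methyltriphenylphosphonium bromide, C[P+](c1ccccc1)(c1ccccc1)c1ccccc1.[Br-]
Why: Wittig methylenation of an aromatic aldehyde with the non-stabilised ylide is fast and leaves Ar–Br and OMe untouched; no stereocentre is formed.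

Step 2
Reactants: 2 2-bromo-4-ethenyl-1-methoxybenzene; 3 2,2-dimethyl-1,3-benzodioxole (catechol acetonide)
Product: 4 4-[2-(3-bromo-4-methoxyphenyl)ethyl]-2,2-dimethyl-1,3-benzodioxole
Conditions: (C5Me4SiMe3)Sc(CH2C6H4NMe2-o)2 (5 mol %), [Ph3C][B(C6F5)4] (5 mol %), 3 (10 equiv), toluene, 70 °C, slow addition of 2 (glovebox)
Reagents that add atoms: none
Why: Proposed new method: a cationic half-sandwich Sc(III) alkyl should metalate C4–H of 3 by O-assisted σ-bond metathesis (the ring-locked ketal oxygen holds its in-plane lone pair toward C4–H, the same C–H that is readily ortho-lithiated), 2,1-insertion of styrene 2 into Sc–aryl then puts the aryl on the terminal carbon and Sc on the benzylic carbon (the regiochemistry of Sc-catalysed styrene polymerisation), and σ-bond metathesis of this benzyl–Sc species with the C4–H of a second molecule of 3 releases the linear bibenzyl 4 and regenerates Sc–aryl with no by-product; the closest known reaction type is the rare-earth-alkyl-catalysed ortho-C–H addition of anisoles, dimethoxyarenes and pyridines to alkenes (linear with vinylarenes), which has not been shown for a catechol ketal (1,3-benzodioxole) as the C–H partner; excess 3 and slow addition of 2 should suppress styrene polyinsertion and a second alkylation at C7, the OMe of 2 is not a competing directing group because its lone pair is turned toward the flanking Br, and Ar–Br is inert to d0 Sc(III).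

Step 3
Reactants: 5 1-ethenyl-3-methoxybenzene (3-vinylanisole); 6 9-borabicyclo[3.3.1]nonane (9-BBN, used as its commercial THF solution); 7 4-iodophenol
Product: 9 4-[2-(3-methoxyphenyl)ethyl]phenol, via B-(3-methoxyphenethyl)-9-BBN 8 (not isolated)
Conditions: 9-BBN, THF, 0 °C → rt; then 7, PdCl2(dppf) (3 mol %), aq. K3PO4, DMF, 60 °C
Reagents that add atoms: none
Why: 9-BBN hydroboration of a styrene is >98% anti-Markovnikov, and the B-alkyl Suzuki–Miyaura coupling of the resulting primary alkylborane with an aryl iodide tolerates the phenol (as phenoxide), so the saturated bridge forms directly without a hydrogenation.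

Step 4
Reactants: 9 4-[2-(3-methoxyphenyl)ethyl]phenol; 4 4-[2-(3-bromo-4-methoxyphenyl)ethyl]-2,2-dimethyl-1,3-benzodioxole
Product: 10 4-[2-[4-methoxy-3-[4-[2-(3-methoxyphenyl)ethyl]phenoxy]phenyl]ethyl]-2,2-dimethyl-1,3-benzodioxole
Conditions: CuI (15 mol %), N,N-dimethylglycine·HCl (45 mol %), Cs2CO3, 1,4-dioxane, 105 °C
Reagents that add atoms: none
Why: Ligand-accelerated Ullmann diaryl ether coupling (Cu(I)/amino acid) joins phenols to electron-rich ortho-alkoxy aryl bromides, and the ketal, methyl ethers and CH2–CH2 bridges are stable to carbonate base.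

Step 5
Reactants: 10 4-[2-[4-methoxy-3-[4-[2-(3-methoxyphenyl)ethyl]phenoxy]phenyl]ethyl]-2,2-dimethyl-1,3-benzodioxole
Product: 11 3-[2-[4-hydroxy-3-[4-[2-(3-hydroxyphenyl)ethyl]phenoxy]phenyl]ethyl]benzene-1,2-diol (target, CNP0185459.0)
Conditions: BBr3 (8 equiv), CH2Cl2, −78 °C → rt; then H2O (degassed work-up)
Reagents that add atoms: none
Why: BBr3 Lewis-acid ether cleavage removes both aryl methyl ethers and the catechol isopropylidene ketal in one operation while the diaryl ether and the bibenzyl bridges are inert, and aqueous hydrolysis of the boron aryloxides frees the four phenols.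

**Compound list**
1 | 3-bromo-4-methoxybenzaldehyde | COc1ccc(C=O)cc1Br | starting material
2 | 2-bromo-4-ethenyl-1-methoxybenzene | COc1ccc(C=C)cc1Br | intermediate
3 | 2,2-dimethyl-1,3-benzodioxole | CC1(C)Oc2ccccc2O1 | starting material
4 | 4-[2-(3-bromo-4-methoxyphenyl)ethyl]-2,2-dimethyl-1,3-benzodioxole | COc1ccc(CCc2cccc3OC(C)(C)Oc23)cc1Br | intermediate
5 | 1-ethenyl-3-methoxybenzene | COc1cccc(C=C)c1 | starting material
6 | 9-borabicyclo[3.3.1]nonane | B1C2CCCC1CCC2 | starting material
7 | 4-iodophenol | Oc1ccc(I)cc1 | starting material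
8 | 9-[2-(3-methoxyphenyl)ethyl]-9-borabicyclo[3.3.1]nonane | COc1cccc(CCB2C3CCCC2CCC3)c1 | intermediate (not isolated)
9 | 4-[2-(3-methoxyphenyl)ethyl]phenol | COc1cccc(CCc2ccc(O)cc2)c1 | intermediate
10 | 4-[2-[4-methoxy-3-[4-[2-(3-methoxyphenyl)ethyl]phenoxy]phenyl]ethyl]-2,2-dimethyl-1,3-benzodioxole | COc1cccc(CCc2ccc(Oc3cc(CCc4cccc5OC(C)(C)Oc45)ccc3OC)cc2)c1 | intermediate
11 | 3-[2-[4-hydroxy-3-[4-[2-(3-hydroxyphenyl)ethyl]phenoxy]phenyl]ethyl]benzene-1,2-diol | Oc1cccc(CCc2ccc(Oc3cc(CCc4cccc(O)c4O)ccc3O)cc2)c1 | target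

**Step count:** 5 steps in total. Longest linear sequence: 4 steps (steps 1, 2, 4, 5); step 3 is a one-step side branch.

**Three steps most likely to fail**

Step 2 (the proposed new C–H addition) is the most likely to fail, through polyinsertion of the electron-rich styrene, Lewis-acid opening of the ketal by the Sc cation, or double alkylation. The fallback uses only known chemistry, sets out from 2 and 3 and comes back at 4. Compound 3 is ortho-lithiated (n-BuLi, THF, 0 °C) to (2,2-dimethyl-1,3-benzodioxol-4-yl)lithium F1, which is quenched with I2 at −78 °C to give 4-iodo-2,2-dimethyl-1,3-benzodioxole F2. Styrene 2 is hydroborated with 9-BBN (6) in THF to 9-[2-(3-bromo-4-methoxyphenyl)ethyl]-9-borabicyclo[3.3.1]nonane F3. F3 is then coupled with F2 under B-alkyl Suzuki conditions (PdCl2(dppf), aq. K3PO4, THF, 40 °C), where the aryl iodide reacts in preference to the hindered, electron-rich ortho-methoxy aryl bromide, giving 4.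

Step 4 (Ullmann coupling) may be sluggish or give hydrodebromination, because bromide 4 is electron-rich and ortho-substituted. The fallback switches to an oxidative boron-based etherification; it sets out from 4 and comes back at 10. Miyaura borylation of 4 (B2pin2, PdCl2(dppf), KOAc, dioxane, 90 °C) gives 2-[5-[2-(2,2-dimethyl-1,3-benzodioxol-4-yl)ethyl]-2-methoxyphenyl]-4,4,5,5-tetramethyl-1,3,2-dioxaborolane F4. Neutral oxidative removal of pinacol (NaIO4, NH4OAc, acetone–water, rt) gives [5-[2-(2,2-dimethyl-1,3-benzodioxol-4-yl)ethyl]-2-methoxyphenyl]boronic acid F5. Chan–Lam–Evans coupling of F5 with phenol 9 (Cu(OAc)2, pyridine, 4 Å MS, CH2Cl2, air, rt) gives 10.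

Step 3 (hydroboration / B-alkyl Suzuki on a free iodophenol) may suffer from slow oxidative addition to the phenoxide, protodeboronation or β-hydride elimination. The fallback builds the bridge as a stilbene and reduces it; it sets out from 5 and 7 and comes back at 9. Mizoroki–Heck coupling of 5 with 7 (Pd(OAc)2, K2CO3, n-Bu4NCl, DMF, 90 °C) gives 4-[(E)-2-(3-methoxyphenyl)ethenyl]phenol F6, and hydrogenation (H2 1 atm, 10% Pd/C, EtOAc, rt) gives 9.

**Further compounds**
F1 | step 2 | (2,2-dimethyl-1,3-benzodioxol-4-yl)lithium | [Li]c1cccc2OC(C)(C)Oc12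
F2 | step 2 | 4-iodo-2,2-dimethyl-1,3-benzodioxole | Ic1cccc2OC(C)(C)Oc12
F3 | step 2 | 9-[2-(3-bromo-4-methoxyphenyl)ethyl]-9-borabicyclo[3.3.1]nonane | COc1ccc(CCB2C3CCCC2CCC3)cc1Br
F4 | step 4 | 2-[5-[2-(2,2-dimethyl-1,3-benzodioxol-4-yl)ethyl]-2-methoxyphenyl]-4,4,5,5-tetramethyl-1,3,2-dioxaborolane | COc1ccc(CCc2cccc3OC(C)(C)Oc23)cc1B1OC(C)(C)C(C)(C)O1
F5 | step 4 | [5-[2-(2,2-dimethyl-1,3-benzodioxol-4-yl)ethyl]-2-methoxyphenyl]boronic acid | COc1ccc(CCc2cccc3OC(C)(C)Oc23)cc1B(O)O
F6 | step 3 | 4-[(E)-2-(3-methoxyphenyl)ethenyl]phenol | COc1cccc(/C=C/c2ccc(O)cc2)c1
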